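**Assumptions (one line each)**
- Pseudomonas fluorescens lipase acetylates the pro-S arm of the diol to give the (S)-monoacetate, and the (R)-SEGPHOS iridium catalyst gives the 3R carbinol. Both are from memory of the literature sense and should be confirmed (Mosher ester); use the enantiomeric ligand if the sense is reversed.
- C6 is not formed selectively in this route: the Co-mediated peroxidation gives both C6 epimers (about 1:1), which are separated after ring closure.

**Retrosynthetic overview**
1. The methyl ester comes from a primary alcohol by late oxidation and esterification, so the ring closure never sees an enolisable ester with a β-leaving group.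
2. The 1,2-dioxane is the only ring made (step 12), by 6-exo-tet SN2 of a C6 tertiary hydroperoxide on a (3R)-mesylate, with inversion to 3S.
3. The C6–OOH comes from Mukaiyama–Isayama peroxidation (Co/O2/Et3SiH) of a C5=C6 trisubstituted alkene.
4. The C5=C6 alkene comes from cross-metathesis of a C1–C5 homoallylic mesylate with an isopropenyl-type alkene made from β-ionone; the cyclohexenone ring is carried intact from β-ionone.
5. C2 comes from lipase desymmetrisation of 2-methylpropane-1,3-diol, and C3 from an Ir-catalysed anti-selective allylation of the derived alcohol.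

**Route**

Step 1
Reactants: 1, β-ionone
Product: 2, 4-oxo-β-ionone
Conditions: CrO3, 3,5-dimethylpyrazole, CH2Cl2, −20 °C
Reagents that add atoms: chromium trioxide, O=[Cr](=O)=O
Why: Allylic oxidation (Salmond conditions) at ring C4, the only allylic CH2 of the dienone, gives the ring enone.

Step 2
Reactants: 2, 4-oxo-β-ionone
Product: 3, 2,4,4-trimethyl-3-(3-oxobutyl)cyclohex-2-en-1-one
Conditions: H2 (1 atm, 1 equiv uptake), 10% Pd/C, EtOAc, rt
Reagents that add atoms: none
Why: Chemoselective catalytic hydrogenation reduces the disubstituted side-chain enone C=C while the hindered tetrasubstituted ring C=C is untouched.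

Step 3
Reactants: 3, the diketone
Product: 4, 2,4,4-trimethyl-3-(3-methylbut-3-en-1-yl)cyclohex-2-en-1-one
Conditions: Ph3PCH3Br, KOt-Bu, THF, 0 °C to rt (1.1 equiv ylide)
Reagents that add atoms: methyltriphenylphosphonium bromide, C[P+](c1ccccc1)(c1ccccc1)c1ccccc1.[Br-]
Why: Wittig methylenation takes the unhindered saturated methyl ketone and leaves the hindered, conjugated ring ketone.

Step 4
Reactants: 5, 2-methylpropane-1,3-diol
Product: 6, (S)-3-hydroxy-2-methylpropyl acetate
Conditions: lipase (Pseudomonas fluorescens lipase, Amano AK; a serine hydrolase), vinyl acetate, CHCl3, rt, run to partial diacetate formation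
Reagents that add atoms: vinyl acetate, C=COC(C)=O
Why: Lipase-catalysed enantioselective transesterification desymmetrises the prochiral diol and sets the first stereocentre (future C2); over-acylation of the minor enantiomer to diacetate raises the ee.

Step 5
Reactants: 6, the (S)-monoacetate
Product: 7, (R)-3-[(tert-butyldiphenylsilyl)oxy]-2-methylpropyl acetate
Conditions: TBDPSCl, imidazole, CH2Cl2, 0 °C
Reagents that add atoms: tert-butyldiphenylsilyl chloride, CC(C)(C)[Si](Cl)(c1ccccc1)c1ccccc1
Why: Fast silylation of the free OH under mild conditions avoids 1,3-acyl migration, which would racemise the monoacetate (the descriptor changes only through CIP priorities).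

Step 6
Reactants: 7, the silyl ether acetate
Product: 8, (R)-3-[(tert-butyldiphenylsilyl)oxy]-2-methylpropan-1-ol
Conditions: K2CO3, MeOH, 0 °C
Reagents that add atoms: none
Why: Base-catalysed transesterification removes the acetate, and the stereocentre is not involved.

Step 7
Reactants: 8, the (R)-alcohol
Product: 9, (2S,3R)-1-[(tert-butyldiphenylsilyl)oxy]-2-methylhex-5-en-3-ol (2,3-anti)
Conditions: allyl acetate, [Ir(cod)Cl]2 (2.5 mol %), (R)-SEGPHOS (5 mol %), 4-cyano-3-nitrobenzoic acid (10 mol %), Cs2CO3 (20 mol %), THF, 100 °C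
Reagents that add atoms: allyl acetate, C=CCOC(C)=O
Why: Krische transfer-hydrogenative allylation from the alcohol oxidation level sets C3 (R, anti to the C2 methyl) under catalyst control, and the epimerisable aldehyde is never isolated.

Step 8
Reactants: 9, the homoallylic alcohol
Product: 10, (2S,3R)-1-[(tert-butyldiphenylsilyl)oxy]-2-methylhex-5-en-3-yl methanesulfonate
Conditions: MsCl, Et3N, CH2Cl2, 0 °C
Reagents that add atoms: methanesulfonyl chloride, CS(=O)(=O)Cl
Why: O-Sulfonylation proceeds with retention and turns the C3 oxygen into the leaving group for the later invertive ring closure.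

Step 9
Reactants: 10, the mesylate; 4, the 1,1-disubstituted alkene (3 equiv, excess recovered)
Product: 11, (2S,3R)-1-[(tert-butyldiphenylsilyl)oxy]-2,6-dimethyl-8-(2,6,6-trimethyl-3-oxocyclohex-1-en-1-yl)oct-5-en-3-yl methanesulfonate (E/Z mixture)
Conditions: Hoveyda–Grubbs II (5 mol %), CH2Cl2, 40 °C
Reagents that add atoms: none
Why: Olefin cross-metathesis of a terminal alkene with a 1,1-disubstituted alkene gives the trisubstituted C5=C6 alkene; its geometry is irrelevant because the next step destroys it, and the tetrasubstituted enone is inert.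

Step 10
Reactants: 11, the trisubstituted alkene
Product: 12, (2S,3R,6RS)-1-[(tert-butyldiphenylsilyl)oxy]-2,6-dimethyl-6-[(triethylsilyl)peroxy]-8-(2,6,6-trimethyl-3-oxocyclohex-1-en-1-yl)octan-3-yl methanesulfonate (about 1:1 at C6)
Conditions: Co(thd)2 (10 mol %), O2 (1 atm), Et3SiH, ClCH2CH2Cl, rt
Reagents that add atoms: dioxygen, O=O; triethylsilane, CC[SiH](CC)CC
Why: Mukaiyama–Isayama hydroperoxysilylation (Co–H hydrogen-atom transfer, then O2 trapping of the tertiary C6 radical) puts the peroxide on C6 with Markovnikov selectivity but no facial control, and the hindered electron-poor enone C=C does not react.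

Step 11
Reactants: 12, the silyl peroxide
Product: 13, (2S,3R,6RS)-1-[(tert-butyldiphenylsilyl)oxy]-6-hydroperoxy-2,6-dimethyl-8-(2,6,6-trimethyl-3-oxocyclohex-1-en-1-yl)octan-3-yl methanesulfonate
Conditions: conc. HCl (cat.), MeOH, 0 °C
Reagents that add atoms: none
Why: Acid methanolysis cleaves the labile O–SiEt3 bond of the silyl peroxide, while the TBDPS ether and the mesylate survive.

Step 12
Reactants: 13, the hydroperoxy mesylate
Product: 14, tert-butyl{(2S)-2-[(3S,6R)-6-methyl-6-[2-(2,6,6-trimethyl-3-oxocyclohex-1-en-1-yl)ethyl]-1,2-dioxan-3-yl]propoxy}diphenylsilane, separated from its (3S,6S) epimer by chromatography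
Conditions: KOt-Bu (1.1 equiv), 18-crown-6, THF, 0 °C; silica chromatography (HPLC if needed)
Reagents that add atoms: none
Why: Intramolecular 6-exo-tet SN2 of the peroxy anion on the secondary mesylate inverts C3 (3R to 3S) and forms the dioxane; the (3S,6R) isomer (C6 methyl cis to the C3 side chain, assigned by NOE) is kept and the 6-epimer is discarded.

Step 13
Reactants: 14, the silyl ether
Product: 15, (2S)-2-[(3S,6R)-6-methyl-6-[2-(2,6,6-trimethyl-3-oxocyclohex-1-en-1-yl)ethyl]-1,2-dioxan-3-yl]propan-1-ol
Conditions: HF·pyridine, pyridine, THF, 0 °C to rt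
Reagents that add atoms: none
Why: Buffered fluoride desilylation frees the primary alcohol without touching the dialkyl peroxide or the enone.

Step 14
Reactants: 15, the alcohol
Product: 16, (2R)-2-[(3S,6R)-6-methyl-6-[2-(2,6,6-trimethyl-3-oxocyclohex-1-en-1-yl)ethyl]-1,2-dioxan-3-yl]propanal
Conditions: Dess–Martin periodinane, NaHCO3, CH2Cl2, 0 °C; used at once
Reagents that add atoms: none
Why: Buffered Dess–Martin oxidation gives the α-chiral aldehyde without epimerisation or β-elimination of the peroxide (the descriptor changes only through CIP priorities).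

Step 15
Reactants: 16, the aldehyde
Product: 17, (2R)-2-[(3S,6R)-6-methyl-6-[2-(2,6,6-trimethyl-3-oxocyclohex-1-en-1-yl)ethyl]-1,2-dioxan-3-yl]propanoic acid
Conditions: NaClO2, NaH2PO4, 2-methyl-2-butene, t-BuOH/H2O, 0 °C to rt
Reagents that add atoms: sodium chlorite, [Na+].[O-]Cl=O
Why: Pinnick oxidation under mildly acidic buffer converts the aldehyde to the acid without enolisation, and the peroxide and enone are inert to chlorite.

Step 16
Reactants: 17, the acid
Product: 18, methyl (2R)-2-[(3S,6R)-6-methyl-6-[2-(2,6,6-trimethyl-3-oxocyclohex-1-en-1-yl)ethyl]-1,2-dioxan-3-yl]propanoate (methyl diacarnoate A)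
Conditions: TMSCHN2, MeOH/toluene, 0 °C
Reagents that add atoms: trimethylsilyldiazomethane, C[Si](C)(C)C=[N+]=[N-]
Why: Diazoalkane esterification is neutral and base-free, so C2 is not epimerised and the peroxide is not opened by retro-Michael elimination.

**Compound list**

1 | β-ionone, (E)-4-(2,6,6-trimethylcyclohex-1-en-1-yl)but-3-en-2-one | CC(=O)/C=C/C1=C(C)CCCC1(C)C | starting material
2 | 4-oxo-β-ionone, (E)-2,4,4-trimethyl-3-(3-oxobut-1-en-1-yl)cyclohex-2-en-1-one | CC(=O)/C=C/C1=C(C)C(=O)CCC1(C)C | intermediate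
3 | 2,4,4-trimethyl-3-(3-oxobutyl)cyclohex-2-en-1-one | CC(=O)CCC1=C(C)C(=O)CCC1(C)C | intermediate
4 | 2,4,4-trimethyl-3-(3-methylbut-3-en-1-yl)cyclohex-2-en-1-one | C=C(C)CCC1=C(C)C(=O)CCC1(C)C | intermediate
5 | 2-methylpropane-1,3-diol | CC(CO)CO | starting material
6 | (S)-3-hydroxy-2-methylpropyl acetate | CC(=O)OC[C@@H](C)CO | intermediate
7 | (R)-3-[(tert-butyldiphenylsilyl)oxy]-2-methylpropyl acetate | CC(=O)OC[C@@H](C)CO[Si](c1ccccc1)(c1ccccc1)C(C)(C)C | intermediate
8 | (R)-3-[(tert-butyldiphenylsilyl)oxy]-2-methylpropan-1-ol | OC[C@@H](C)CO[Si](c1ccccc1)(c1ccccc1)C(C)(C)C | intermediate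
9 | (2S,3R)-1-[(tert-butyldiphenylsilyl)oxy]-2-methylhex-5-en-3-ol | CC(C)(C)[Si](c1ccccc1)(c1ccccc1)OC[C@H](C)[C@H](O)CC=C | intermediate
10 | (2S,3R)-1-[(tert-butyldiphenylsilyl)oxy]-2-methylhex-5-en-3-yl methanesulfonate | CC(C)(C)[Si](c1ccccc1)(c1ccccc1)OC[C@H](C)[C@H](OS(C)(=O)=O)CC=C | intermediate
11 | (2S,3R)-1-[(tert-butyldiphenylsilyl)oxy]-2,6-dimethyl-8-(2,6,6-trimethyl-3-oxocyclohex-1-en-1-yl)oct-5-en-3-yl methanesulfonate (E/Z) | CC(C)(C)[Si](c1ccccc1)(c1ccccc1)OC[C@H](C)[C@H](OS(C)(=O)=O)CC=C(C)CCC1=C(C)C(=O)CCC1(C)C | intermediate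
12 | (2S,3R,6RS)-6-[(triethylsilyl)peroxy] mesylate (C6 about 1:1) | CC(C)(C)[Si](c1ccccc1)(c1ccccc1)OC[C@H](C)[C@H](OS(C)(=O)=O)CCC(C)(OO[Si](CC)(CC)CC)CCC1=C(C)C(=O)CCC1(C)C | intermediate
13 | (2S,3R,6RS)-6-hydroperoxy mesylate (C6 about 1:1) | CC(C)(C)[Si](c1ccccc1)(c1ccccc1)OC[C@H](C)[C@H](OS(C)(=O)=O)CCC(C)(OO)CCC1=C(C)C(=O)CCC1(C)C | intermediate
14 | TBDPS ether of (2S)-2-[(3S,6R)-6-methyl-6-[2-(2,6,6-trimethyl-3-oxocyclohex-1-en-1-yl)ethyl]-1,2-dioxan-3-yl]propan-1-ol | CC(C)(C)[Si](c1ccccc1)(c1ccccc1)OC[C@H](C)[C@@H]1CC[C@@](C)(CCC2=C(C)C(=O)CCC2(C)C)OO1 | intermediate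
15 | (2S)-2-[(3S,6R)-6-methyl-6-[2-(2,6,6-trimethyl-3-oxocyclohex-1-en-1-yl)ethyl]-1,2-dioxan-3-yl]propan-1-ol | OC[C@H](C)[C@@H]1CC[C@@](C)(CCC2=C(C)C(=O)CCC2(C)C)OO1 | intermediate
16 | (2R)-2-[(3S,6R)-…-1,2-dioxan-3-yl]propanal | O=C[C@H](C)[C@@H]1CC[C@@](C)(CCC2=C(C)C(=O)CCC2(C)C)OO1 | intermediate
17 | (2R)-2-[(3S,6R)-…-1,2-dioxan-3-yl]propanoic acid | OC(=O)[C@H](C)[C@@H]1CC[C@@](C)(CCC2=C(C)C(=O)CCC2(C)C)OO1 | intermediate
18 | methyl (2R)-2-[(3S,6R)-6-methyl-6-[2-(2,6,6-trimethyl-3-oxocyclohex-1-en-1-yl)ethyl]-1,2-dioxan-3-yl]propanoate | COC(=O)[C@H](C)[C@@H]1CC[C@@](C)(CCC2=C(C)C(=O)CCC2(C)C)OO1 | target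

**Totals**
- Total steps: 16.
- Longest linear sequence: 13 steps (5 to 18, steps 4–16). The β-ionone branch is 3 steps before the convergent step 9.

**Three steps most likely to fail, with fallbacks**

1. Step 12, the SN2 ring closure. The mesylate carbon is secondary and β-branched, and E2 elimination or intramolecular Weitz–Scheffer attack of the peroxy anion on the enone can compete. Fallback: close the ring by peroxy-Michael addition instead. Make the (E)-2-methyl-2-enoate at C1–C3 (C3 aldehyde plus Ph3P=C(Me)CO2Me) and cyclise the C6 hydroperoxide 6-exo-trig (Et2NH, CF3CH2OH), then separate diastereomers.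

2. Step 10, the Co-mediated peroxidation. It gives no control at C6, so half the material is lost at the step 12 separation, and yields are moderate. Fallback: form the C6–O bond stereospecifically. Build the (E)-C6=C1′ trisubstituted alkene, carry out Shi epoxidation, open the epoxide at the tertiary carbon with H2O2/phosphomolybdic acid (inversion), ring-close as in step 12, then remove the extra C1′–OH by mesylation, elimination into conjugation with the enone, and diimide reduction.

3. Step 9, the cross-metathesis to a trisubstituted alkene. Homodimerisation and low conversion are the risks. Fallback: join the fragments by Wittig olefination. Protect 9 as its TBS ether, ozonolyse and reduce to the C5 alcohol, convert to the iodide and phosphonium salt, and react the ylide with methyl ketone 3; then remove the TBS group and mesylate to rejoin the route at 11.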